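You have 5 questions on 4 ways of running one reaction, and you carry one number through them.

common to all: free catalyst 85 µM

|  | starting material | reagent | remark | time |
|---|---|---|---|---|
| autumn | 0.010 M | 0.0110 M | a single well-mixed tank run continuously and read at steady state, 6.0 d in it on average |  |
| winter | 0.010 M | 0.0110 M (fed, over 3.00 d) | all but reagent at the start; reagent goes in evenly over 3.00 d, the run ends at 6.0 d | 6.0 d |
| midnight | 0.010 M | 0.0110 M | a closed flask charged with all of it at once and left for 6.0 d | 6.0 d |
| noon | 0.010 M (fed, over 3.00 d) | 0.0110 M | a stirred flask in which starting material is dosed at a steady rate over 3.00 d without added volume, worked up at 6.0 d | 6.0 d |

    catalyst intermediate B → free catalyst + product (k1 = 7.6 /h)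
    starting material + free catalyst ⇌ catalyst intermediate A (K2 = 190 /M, k2 = 200 /M/h)
    2 free catalyst ⇌ resting dimer, settled at all times (K3 = 49000 /M)
    reagent + catalyst intermediate A → catalyst intermediate B (k4 = 870 /M/h)

- where a step has two of a species, its rate is k times that concentration squared, and two are used at each turn
- the stated concentrations are those of everything mixed, before any reaction; amounts are the same in each set-up
- the feed brings no volume worth counting
- run time (winter): 6.0 d

- the set-up with the highest amount of product at the outlet or at the end, in percent of the starting material put in ("none" if the first two lie within 2 percentage points) (autumn / winter / midnight / noon / none)
- amount of product at the outlet or at the end, in percent of the starting material put in, autumn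
- amount of product at the outlet or at the end, in percent of the starting material put in, winter
- amount of product at the outlet or at the end, in percent of the starting material put in, midnight
- amount of product at the outlet or at the end, in percent of the starting material put in, noon

Ask first what end state the midnight flask, charged at once, is heading for. The reagent step and the release of product run one way, and reagent is charged at 1.10 times the starting material, so starting material is the limiting reagent and product, as a fraction of the charge, climbs towards 100 percent.

How fast it climbs goes with the free catalyst. At the charge, with both intermediates in steady state, each free catalyst has beside it 0.188 of catalyst intermediate A and 0.237 of catalyst intermediate B, which makes 1.43 with itself. Balancing these against the resting dimer, which holds two catalysts each, leaves 23.1 µM free. That is 27.1% of the catalyst charge, with 61.3% in the dimer, the resting state. Of catalyst intermediate A formed, 90.1% goes on with reagent; the remainder returns to starting material and free catalyst.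

Multiply the forward constant of step 2 by that free catalyst and that share, and you get 0.0997 /d: the turnover constant, the fraction of the remaining starting material that becomes product per day, a pseudo-first-order constant with the concentrations held at their charge. So the midnight curve leaves zero with that slope. It would cross half the charge at 6.95 d, later than the end of the run, and its knee, at 10.0 d, lies beyond the run as well. On this reckoning midnight stands at 45.0% at 6.0 d, still rising. Here the hand reckoning stops.

The forecast names midnight as best, with 44.2% there (42.5% to 46%), 40.6% for winter, 36.8% for autumn and 35.6% for noon, holding that “the all-at-once batch gets furthest”. Your figure for midnight stands above its 44.2%, inside its range.

The flask gives midnight as best at 44.4%, ahead of winter at 40.9%, autumn at 36.7% and noon at 35.7%. The midnight flask ends on the rising part of its curve, with 55.6% of its starting material left, and at 60.0 d its product stands at 98.8%. Now take the turnover constant, as reckoned at the charge, to the autumn tank, where feed and turnover balance: the fraction left is one over one plus 0.0997 /d times the 6.0 d spent in it on average, which gives an estimate of 37.4% product. The tank reads 36.7%, with 63.2% of the starting material at the outlet.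

Its constants are assumed; no experiment stands behind them.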